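## The problem

CNP0233274.1 is a fully substituted benzene ring, a phloroglucinol monomethyl ether, joined through one CH2 group to C3 of a 6-ethyl-4-hydroxy-5-methyl-2-pyrone. The two rings share no other bond, so they can be made apart and joined late. All six positions of the arene differ and their order is fixed: the methoxy group lies between the acyl carbon and the bridge carbon, and the prenyl group lies between the two free hydroxyls. Three different carbon substituents therefore have to be placed around three oxygens without positional isomers. The only stereocentre is the R-configured carbon α to the aryl ketone; its methyl and ethyl groups differ by one CH2, and no second stereocentre exists to control it, so a reagent or catalyst must set it. That centre is enolisable, so once the ketone exists it should not meet strong base, hot acid or a Lewis acid. The prenyl olefin between two phenols cyclises to a chroman in acid and would not survive catalytic hydrogenation; the hydroxypyrone is an acidic vinylogous acid that quenches organometallics and can react twice with one-carbon electrophiles. The feature that opens the problem is that the ketone carbon is bonded directly to a ring carbon flanked by two oxygens. At the aldehyde level it is a non-enolisable formyl group that directed metalation can deliver, and the neighbouring carbon, with its ethyl group read as a reduced vinyl group, is the methyl-bearing terminus of a crotyl unit.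

## Retrosynthesis

The first cut removes the methylene carbon. Both of its C–C bonds are broken, the one to pyrone C3 and the one to the single unsubstituted ring carbon of the arene, giving the acylphloroglucinol 14, the hydroxypyrone 19 and a one-carbon electrophile at the formaldehyde level. The neighbouring options, building the pyrone on an arylmethyl side chain or attaching the bridge early, would carry an acidic pyrone through organolithium steps or add steps after the stereocentre exists. The cut is convergent: 14 holds 21 of the 33 heavy atoms and the stereocentre, and 19 is an achiral eight-carbon heterocycle. The forward reaction must be a crossed coupling. The pyrone is first turned into the electrophilic methide 21 through its Mannich base 20, and 14, which has exactly one free ring position, must capture it before a second pyrone does.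

Within 14 no skeletal bond is cut next; three functional-group changes lead back to a homoallylic alcohol. The phenols are masked as methoxymethyl ethers (13), the ketone is read as an oxidised carbinol (12), and the ethyl group as a saturated vinyl group (11). The stereocentre dictates the order. While its neighbour is a carbinol it is not acidic, so the vinyl group is saturated before the alcohol is oxidised; the reverse order would pass through a β,γ-unsaturated ketone whose α-hydrogen is both allylic and α to carbonyl. The forward steps must reduce a monosubstituted olefin beside a trisubstituted one without a metal catalyst, oxidise a hindered benzylic alcohol under neutral conditions, and remove two acetals with acid mild enough to spare the prenyl group and the ketone. These steps add no complexity; they exist so that the stereocentre can be made where it is easy.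

The central cut is the bond between the carbinol carbon and the methyl-bearing carbon of 11, which gives the aryl aldehyde 8 and the (E)-crotylboronate 9. Cutting one bond further out, between arene and carbonyl carbon, would need an enantiopure 2-methylbutanoyl donor of the rarer R series and, in a Friedel–Crafts version, its exposure to a Lewis acid. Cutting one bond further in, at the methyl or ethyl group, would mean an asymmetric enolate alkylation of a di-ortho-substituted aryl ketone that must tell methyl from ethyl. The crotyl cut replaces that distinction by methyl versus vinyl and moves the task to an aldehyde that cannot enolise. Precursor 8 is achiral and 9 is a commercial reagent, so all stereochemical information comes from the catalyst. The forward reaction must pass through a closed chair so that E geometry becomes anti, and must choose one aldehyde face. The carbinol configuration formed at the same time does not matter, because that centre is later oxidised.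

Aldehyde 8 is taken apart by two aryl–carbon cuts, both directed by the ring oxygens. The formyl–aryl bond is cut first to give arene 5, then the prenyl CH2–aryl bond to give the bis(methoxymethyl) ether 2 and prenyl bromide 3; 2 comes from 5-methoxyresorcinol 1. The neighbouring choice, electrophilic formylation and C-prenylation of free phenols, gives positional mixtures and poor C-alkylation. The order of the metalations has a structural reason. In 2 the carbon between the two acetal oxygens is the most acidic, and that is where the prenyl group belongs. Once it is filled, the two remaining ring hydrogens of 5 are equivalent, so the formyl group can enter only one kind of position. Each cut removes one substituent and the sequence ends in a symmetrical commercial phenol. The forward reactions ask that aryllithiums 4 and 6 form on the ring and not at the benzylic–allylic CH2.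

Pyrone 19 is cut at C4–C5 and O1–C2 into malonyl dichloride 17 and the silyl enol ether 16 of 3-pentanone 15. A linear route through acylation of a β-keto ester dianion is of similar length. The annulation is preferred because the symmetrical ketone removes any regiochemical question and both ring bonds form in one operation. The forward step requires C-acylation of 16 followed by lactonisation of the keto acid chloride 18.

## Roads not taken

Alternative 1: The cut runs through the benzene ring. Opening the bond between the acyl-bearing ring carbon and its neighbour unfolds the acylphloroglucinol into methyl (8R)-8-methyl-3,5,7-trioxodecanoate A2, which would be assembled from (2R)-2-methylbutanoic acid A3 by chain extension. In the forward step the polyanion of A2 in aqueous KOH closes by intramolecular Claisen condensation and aromatises to (2R)-2-methyl-1-(2,4,6-trihydroxyphenyl)butan-1-one A1.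
- Merits: it is biomimetic, it makes the ring, all three oxygens and the acyl group in one operation, and it reaches A1 in fewer steps than the chosen plan needs for 13, without organolithiums or an asymmetric catalyst. In that respect it is the better road.
- Weak points: the stereocentre of A2 sits α to a carbonyl that must be enolised for the cyclisation, in strong aqueous base, and A1 is again an aryl ketone with an α-hydrogen in KOH, so loss of configuration is the expected failure. A3 is the less accessible antipode. A1 is symmetrical, and the target then demands O-methylation of a chelated ortho hydroxyl (the least reactive oxygen), mono-C-prenylation at the ring carbon remote from that methoxy group, and bridging at the other. Direct C-prenylation of acylphloroglucinols is poorly selective and over-alkylates.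
- Comparison: the chosen plan gives up the short entry. In return every substituent is placed by directed metalation with no isomer choice, and the stereocentre is made beside a carbinol and never sees base.

Alternative 2: The cut removes the two pyrone bonds C4–C5 and O1–C2, leaving the arylmethylmalonyl dichloride A5 and the silyl enol ether 16. In the forward step A5, reacting as its chlorocarbonyl ketene, acylates 16 at carbon and lactonises to the di-O-acetyl derivative A4 of the target, which is then deacetylated.
- Merits: the bridge carbon is bonded to the arene before the pyrone exists, so only the crossed product can form, and self-coupling of the pyrone, the main risk of step 10, is impossible. Here it is better than the chosen plan. The annulation is the same reaction type as step 9.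
- Weak points: A5 carries a prenyl olefin, an epimerisable ketone and two aryl acetates, and must be made into a bis(acid chloride) that then liberates acid in the annulation; addition of that acid to the prenyl group and cyclisation onto it are likely. The arylmethylmalonic acid has to be built on the finished arene through a benzylic electrophile or a second formylation, several steps after the stereocentre is in place. The strategy also does not say how the stereocentre is made, so it answers the last bond and not the main problem. The final deacetylation is one more step.
- Comparison: the chosen plan meets the self-coupling risk by staging, with 19 fully converted into 20 before 14 is added, and by the single free ring carbon of 14. It is several steps shorter after 14.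

Alternative 3: The cut is the aryl–carbonyl bond. A3 is carried as the aryl ester A7, 3-(tert-butyldimethylsilyloxy)-5-methoxy-2-(3-methylbut-2-enyl)phenyl (2R)-2-methylbutanoate. Irradiation near 254 nm moves the acyl group from oxygen to the adjacent free ring carbon and gives the ketone A6.
- Merits: the stereocentre is bought, not made. The acyl radical keeps its configuration because the stereocentre is not the radical site. No Lewis acid is used. The ortho and para shifts converge on 14 after desilylation. No redox adjustment is needed, so the road to 14 is probably one or two steps shorter than the chosen one. That advantage is real.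
- Weak points: A3 must be sourced in the rarer R form. A prenylated, electron-rich arene is irradiated at short wavelength, and the ortho-hydroxy ketone product absorbs the same light and slows conversion. Cage escape with loss of the acyl group, decarbonylation of the secondary acyl radical, and light-induced cyclisation of the prenyl group onto the phenol all compete. A7 must be made by silylating one and acylating the other of two equivalent hydroxyls, a statistical desymmetrisation.
- Comparison: the chosen plan is longer in redox steps. It offers thermal steps of predictable conversion, either enantiomer from the choice of catalyst antipode, and independence from the supply of A3.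

Key step: step 4

Remark on the chemistry: the facial preference established for simple aryl aldehydes (Re-face attack with the R-configured phosphoric acid) is assumed to hold for aldehyde 8. If a trial run shows the opposite sense, the catalyst antipode is used and nothing else changes.

## Route

Step 1
Reactants: 1 5-methoxyresorcinol (5-methoxybenzene-1,3-diol)
Product: 2 1-methoxy-3,5-bis(methoxymethoxy)benzene
Conditions: MOMCl (2.5 equiv), iPr2NEt (3 equiv), CH2Cl2, 0 °C → rt
Reagents that add atoms: chloromethyl methyl ether, COCCl
Why: O-Alkylation of both phenols by the reactive α-chloro ether (acetal formation); the methoxymethyl ethers are chosen because they are the directing groups for the two metalations that follow.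

Step 2
Reactants: 2 1-methoxy-3,5-bis(methoxymethoxy)benzene; 3 prenyl bromide (1-bromo-3-methylbut-2-ene)
Product: 5 5-methoxy-1,3-bis(methoxymethoxy)-2-(3-methylbut-2-en-1-yl)benzene, via aryllithium 4 (not isolated)
Conditions: n-BuLi (1.1 equiv), THF, 0 °C; then 3, −78 °C → rt
Reagents that add atoms: none
Why: Directed ortho-metalation; the C–H between the two chelating acetal oxygens is the most acidic ring position, and the aryllithium should alkylate the primary allylic bromide by SN2 substitution.

Step 3
Reactants: 5 5-methoxy-1,3-bis(methoxymethoxy)-2-(3-methylbut-2-en-1-yl)benzene
Product: 8 6-methoxy-2,4-bis(methoxymethoxy)-3-(3-methylbut-2-en-1-yl)benzaldehyde, via aryllithium 6 (not isolated), via lithium aminoalkoxide 7 (not isolated)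
Conditions: n-BuLi (1.2 equiv), TMEDA, THF, −20 → 0 °C; DMF, −78 °C → rt; H2O
Reagents that add atoms: N,N-dimethylformamide, CN(C)C=O
Why: Second directed ortho-metalation; the two remaining ring hydrogens are equivalent and each is flanked by a methoxy and an acetal oxygen, so only one aldehyde can form. Formylation with the formamide proceeds through a tetrahedral aminoalkoxide that releases the aldehyde only on aqueous work-up.

Step 4
Reactants: 8 6-methoxy-2,4-bis(methoxymethoxy)-3-(3-methylbut-2-en-1-yl)benzaldehyde; 9 (E)-crotylboronic acid pinacol ester (2-[(2E)-but-2-en-1-yl]-4,4,5,5-tetramethyl-1,3,2-dioxaborolane)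
Product: 11 (1R,2R)-1-[6-methoxy-2,4-bis(methoxymethoxy)-3-(3-methylbut-2-en-1-yl)phenyl]-2-methylbut-3-en-1-ol, via borate ester 10 (not isolated)
Conditions: (R)-3,3′-bis(2,4,6-triisopropylphenyl)-1,1′-binaphthyl-2,2′-diyl hydrogen phosphate (5 mol %), 9 (1.3 equiv), toluene, −30 → 0 °C; aqueous work-up
Reagents that add atoms: none
Why: The closest known reaction type is the chiral phosphoric acid-catalysed allyl- and crotylboration of aryl aldehydes with pinacol boronates. The aldehyde oxygen binds boron and the crotyl group is transferred through a closed six-membered chair transition state, while the catalyst hydrogen-bonds through its acidic proton to a boronate oxygen and holds the formyl hydrogen with its phosphoryl oxygen. No ring is closed; one C–C bond and two stereocentres are formed. The relative configuration follows from the E geometry of 9: the crotyl methyl and the aryl group both sit equatorial in the chair, which gives the anti adduct. The absolute configuration is set by the catalyst, whose triisopropylphenyl walls leave one aldehyde face open; Re-face attack gives 1R and, through the chair, 2R at the methyl-bearing carbon, the centre that is kept. The step therefore needs enantioface selectivity above all, since an adduct formed through the chair on the other face would end as the S ketone. The substrate supports this: the formyl group cannot enolise and is the only carbonyl, both phenols are masked so no acidic OH competes for the catalyst, and the prenyl olefin and the acetals are inert to a few mol % of a phosphoric acid in toluene below 0 °C. The borate ester 10 formed first is cleaved on aqueous work-up.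

Step 5
Reactants: 11 (1R,2R)-1-[6-methoxy-2,4-bis(methoxymethoxy)-3-(3-methylbut-2-en-1-yl)phenyl]-2-methylbut-3-en-1-ol
Product: 12 (1R,2R)-1-[6-methoxy-2,4-bis(methoxymethoxy)-3-(3-methylbut-2-en-1-yl)phenyl]-2-methylbutan-1-ol
Conditions: 2-nitrobenzenesulfonylhydrazide (5 equiv), Et3N, CH2Cl2, rt
Reagents that add atoms: none
Why: Diimide reduction; concerted syn transfer of two hydrogens is much faster to a monosubstituted olefin than to a trisubstituted one, so the vinyl group should be saturated and the prenyl group left. No metal is present that could isomerise the olefins or touch the benzylic C–O bond, and neither stereocentre is involved.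

Step 6
Reactants: 12 (1R,2R)-1-[6-methoxy-2,4-bis(methoxymethoxy)-3-(3-methylbut-2-en-1-yl)phenyl]-2-methylbutan-1-ol
Product: 13 (2R)-1-[6-methoxy-2,4-bis(methoxymethoxy)-3-(3-methylbut-2-en-1-yl)phenyl]-2-methylbutan-1-one
Conditions: Dess–Martin periodinane (1.5 equiv), pyridine, CH2Cl2, 0 °C → rt
Reagents that add atoms: none
Why: Dess–Martin oxidation of a hindered benzylic alcohol under buffered, near-neutral conditions; the carbinol stereocentre is removed on purpose and the α-centre is not enolised at this pH and temperature.

Step 7
Reactants: 13 (2R)-1-[6-methoxy-2,4-bis(methoxymethoxy)-3-(3-methylbut-2-en-1-yl)phenyl]-2-methylbutan-1-one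
Product: 14 (2R)-1-[2,4-dihydroxy-6-methoxy-3-(3-methylbut-2-en-1-yl)phenyl]-2-methylbutan-1-one
Conditions: HCl (3 M aq., 5 equiv), MeOH, rt
Reagents that add atoms: none
Why: Acid-catalysed acetal exchange with methanol removes both methoxymethyl groups as the volatile dimethyl acetal; room temperature and dilute acid are chosen to stay below the threshold for chroman formation and for enolisation of the hindered ketone.

Step 8
Reactants: 15 3-pentanone
Product: 16 (Z)-3-(trimethylsilyloxy)pent-2-ene
Conditions: TMSOTf (1.1 equiv), Et3N (1.3 equiv), Et2O, 0 °C → rt
Reagents that add atoms: trimethylsilyl trifluoromethanesulfonate, C[Si](C)(C)OS(=O)(=O)C(F)(F)F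
Why: Soft enolisation and O-silylation of a ketone with a silyl triflate and a tertiary amine; the ketone is symmetrical, so there is no regiochemical question, and the olefin geometry (mainly Z) is lost in the next step.

Step 9
Reactants: 16 (Z)-3-(trimethylsilyloxy)pent-2-ene; 17 malonyl dichloride
Product: 19 6-ethyl-4-hydroxy-5-methyl-2H-pyran-2-one, via keto acid chloride 18 (not isolated)
Conditions: Et2O, −78 °C → rt
Reagents that add atoms: none
Why: Annulation of a silyl enol ether with malonyl dichloride to a 4-hydroxy-2-pyrone: C-acylation of the enol ether gives the 3,5-dioxo acid chloride, whose enol oxygen then closes the lactone.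

Step 10
Reactants: 19 6-ethyl-4-hydroxy-5-methyl-2H-pyran-2-one; 14 (2R)-1-[2,4-dihydroxy-6-methoxy-3-(3-methylbut-2-en-1-yl)phenyl]-2-methylbutan-1-one
Product: 22 3-{[2,4-dihydroxy-6-methoxy-5-[(2R)-2-methylbutanoyl]-3-(3-methylbut-2-en-1-yl)phenyl]methyl}-6-ethyl-4-hydroxy-5-methyl-2H-pyran-2-one (CNP0233274.1), via pyrone Mannich base 20 (not isolated), via pyrone methide 21 (not isolated)
Conditions: 19, Eschenmoser's salt (1.0 equiv), MeCN, rt; then 14 (1.0 equiv), 50 °C
Reagents that add atoms: N,N-dimethylmethyleneiminium iodide (Eschenmoser's salt), C=[N+](C)C.[I-]
Why: Mannich reaction at the nucleophilic C3 of the hydroxypyrone, loss of dimethylamine to the 3-methylene-2,4-dione, and conjugate addition of the one free, hydroxyl-activated ring carbon of 14 (a three-component Mannich-type methylene bridging). Converting all of 19 into 20 before 14 is added suppresses self-coupling of the pyrone, and the mildly acidic, base-free medium leaves the α-stereocentre and the prenyl group alone.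

## Compound list

1 | 5-methoxyresorcinol (5-methoxybenzene-1,3-diol) | COc1cc(O)cc(O)c1 | starting material
2 | 1-methoxy-3,5-bis(methoxymethoxy)benzene | COCOc1cc(OC)cc(OCOC)c1 | intermediate
3 | prenyl bromide (1-bromo-3-methylbut-2-ene) | CC(C)=CCBr | starting material
4 | [4-methoxy-2,6-bis(methoxymethoxy)phenyl]lithium, formed and consumed in step 2 | [Li]c1c(OCOC)cc(OC)cc1OCOC | intermediate
5 | 5-methoxy-1,3-bis(methoxymethoxy)-2-(3-methylbut-2-en-1-yl)benzene | COCOc1cc(OC)cc(OCOC)c1CC=C(C)C | intermediate
6 | [6-methoxy-2,4-bis(methoxymethoxy)-3-(3-methylbut-2-en-1-yl)phenyl]lithium, formed and consumed in step 3 | [Li]c1c(OC)cc(OCOC)c(CC=C(C)C)c1OCOC | intermediate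
7 | lithium (dimethylamino)[6-methoxy-2,4-bis(methoxymethoxy)-3-(3-methylbut-2-en-1-yl)phenyl]methanolate, racemic at the aminal carbon, formed and consumed in step 3 | [Li]OC(N(C)C)c1c(OC)cc(OCOC)c(CC=C(C)C)c1OCOC | intermediate
8 | 6-methoxy-2,4-bis(methoxymethoxy)-3-(3-methylbut-2-en-1-yl)benzaldehyde | O=Cc1c(OC)cc(OCOC)c(CC=C(C)C)c1OCOC | intermediate
9 | (E)-crotylboronic acid pinacol ester (2-[(2E)-but-2-en-1-yl]-4,4,5,5-tetramethyl-1,3,2-dioxaborolane) | C/C=C/CB1OC(C)(C)C(C)(C)O1 | starting material
10 | 2-{(1R,2R)-1-[6-methoxy-2,4-bis(methoxymethoxy)-3-(3-methylbut-2-en-1-yl)phenyl]-2-methylbut-3-en-1-yloxy}-4,4,5,5-tetramethyl-1,3,2-dioxaborolane, formed and consumed in step 4 | C=C[C@@H](C)[C@@H](OB1OC(C)(C)C(C)(C)O1)c1c(OC)cc(OCOC)c(CC=C(C)C)c1OCOC | intermediate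
11 | (1R,2R)-1-[6-methoxy-2,4-bis(methoxymethoxy)-3-(3-methylbut-2-en-1-yl)phenyl]-2-methylbut-3-en-1-ol | C=C[C@@H](C)[C@@H](O)c1c(OC)cc(OCOC)c(CC=C(C)C)c1OCOC | intermediate
12 | (1R,2R)-1-[6-methoxy-2,4-bis(methoxymethoxy)-3-(3-methylbut-2-en-1-yl)phenyl]-2-methylbutan-1-ol | CC[C@@H](C)[C@@H](O)c1c(OC)cc(OCOC)c(CC=C(C)C)c1OCOC | intermediate
13 | (2R)-1-[6-methoxy-2,4-bis(methoxymethoxy)-3-(3-methylbut-2-en-1-yl)phenyl]-2-methylbutan-1-one | CC[C@@H](C)C(=O)c1c(OC)cc(OCOC)c(CC=C(C)C)c1OCOC | intermediate
14 | (2R)-1-[2,4-dihydroxy-6-methoxy-3-(3-methylbut-2-en-1-yl)phenyl]-2-methylbutan-1-one | CC[C@@H](C)C(=O)c1c(OC)cc(O)c(CC=C(C)C)c1O | intermediate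
15 | 3-pentanone | CCC(=O)CC | starting material
16 | (Z)-3-(trimethylsilyloxy)pent-2-ene | C/C=C(\O[Si](C)(C)C)CC | intermediate
17 | malonyl dichloride (propanedioyl dichloride) | O=C(Cl)CC(=O)Cl | starting material
18 | 4-methyl-3,5-dioxoheptanoyl chloride, racemic, formed and consumed in step 9 | CCC(=O)C(C)C(=O)CC(=O)Cl | intermediate
19 | 6-ethyl-4-hydroxy-5-methyl-2H-pyran-2-one | CCc1oc(=O)cc(O)c1C | intermediate
20 | 3-[(dimethylamino)methyl]-6-ethyl-4-hydroxy-5-methyl-2H-pyran-2-one, present as its hydroiodide, formed and consumed in step 10 | CCc1oc(=O)c(CN(C)C)c(O)c1C | intermediate
21 | 6-ethyl-5-methyl-3-methylidene-2H-pyran-2,4(3H)-dione, formed and consumed in step 10 | CCC1=C(C)C(=O)C(=C)C(=O)O1 | intermediate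
22 | 3-{[2,4-dihydroxy-6-methoxy-5-[(2R)-2-methylbutanoyl]-3-(3-methylbut-2-en-1-yl)phenyl]methyl}-6-ethyl-4-hydroxy-5-methyl-2H-pyran-2-one (CNP0233274.1) | CCc1oc(=O)c(Cc2c(O)c(CC=C(C)C)c(O)c(C(=O)[C@H](C)CC)c2OC)c(O)c1C | target

## Step count and risk

Total step count: 10 (steps 1–7 on the arene, steps 8–9 on the pyrone, step 10 the union).
Longest linear sequence: 8 steps (steps 1–7 and step 10).

Least certain steps:

Step 4 (key step). The aldehyde is di-ortho-substituted and electron-rich, so allyl transfer may be slow. The uncatalysed pathway, or binding of the acid by the neighbouring acetal oxygen in place of the boronate, could then erode facial selectivity; because the two new centres are coupled through the chair, any such erosion appears directly at the centre that is kept. The fallback replaces catalyst control by stoichiometric reagent control. It sets out from 8. (E)-Crotyldiisopinocampheylborane F1 is generated in the usual way from (E)-but-2-ene (n-BuLi, KOt-Bu, THF, −78 → −45 °C), (+)-B-methoxydiisopinocampheylborane derived from (−)-α-pinene, and BF3·OEt2. This antipode is the one expected to attack the Re face. F1 is much more electrophilic at boron than a pinacol boronate and should add to 8 at −78 °C through the same chair to give the diisopinocampheylborinate of 11 F2. Oxidative work-up (NaOH, H2O2) releases the alcohol, and the route is rejoined at 11.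

Step 3. Deprotonation at the benzylic–allylic CH2 of the prenyl group may compete with ring lithiation; this would lead to side-chain isomerisation or side-chain formylation. The fallback avoids C–H deprotonation. It sets out from 5: ring bromination with N-bromosuccinimide (MeCN, −20 °C; the two free ring positions are equivalent) gives 2-bromo-1-methoxy-3,5-bis(methoxymethoxy)-4-(3-methylbut-2-en-1-yl)benzene F3. Bromine–lithium exchange (n-BuLi, THF, −78 °C), which is far faster than any deprotonation, regenerates 6, and the formamide quench of step 3 rejoins the route at 8.

Step 7. Acid may induce cyclisation of the prenyl olefin onto a freed neighbouring phenol, and prolonged exposure may cause slow enolisation of the ketone and erosion of configuration. The fallback is a non-protic ether exchange. It sets out from 13: TMSOTf and 2,2′-bipyridyl (CH2Cl2, 0 °C) transfer the methoxymethyl groups to the pyridine nitrogen and leave (2R)-1-[6-methoxy-3-(3-methylbut-2-en-1-yl)-2,4-bis(trimethylsilyloxy)phenyl]-2-methylbutan-1-one F4. Water at neutral pH hydrolyses F4, and the route is rejoined at 14.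

Step 10. If methide formation outruns its capture, the pyrone may couple with itself through the one-carbon unit. The methide may also add to the prenyl olefin as a heterodiene, and the Mannich step is reversible. The fallback reverses the roles of the partners. It sets out from 14: aminomethylation of the one free ring carbon with Eschenmoser's salt (MeCN, rt) gives (2R)-1-{3-[(dimethylamino)methyl]-4,6-dihydroxy-2-methoxy-5-(3-methylbut-2-en-1-yl)phenyl}-2-methylbutan-1-one F5. Heating F5 with 19 (dioxane, 80 °C) expels dimethylamine to give the ortho-quinone methide (2R)-1-[6-hydroxy-2-methoxy-3-methylidene-5-(3-methylbut-2-en-1-yl)-4-oxocyclohexa-1,5-dien-1-yl]-2-methylbutan-1-one F6, which the pyrone captures at C3, and the route is rejoined at 22. In this order no pyrone-derived electrophile exists, so pyrone self-coupling is excluded.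

## Further compounds

F1 | step 4 | [(2E)-but-2-en-1-yl]bis[(1S,2R,3S,5S)-2,6,6-trimethylbicyclo[3.1.1]heptan-3-yl]borane ((E)-crotyldiisopinocampheylborane from (−)-α-pinene) | C/C=C/CB([C@H]1C[C@H]2C[C@@H]([C@@H]1C)C2(C)C)[C@H]1C[C@H]2C[C@@H]([C@@H]1C)C2(C)C
F2 | step 4 | (1R,2R)-1-[6-methoxy-2,4-bis(methoxymethoxy)-3-(3-methylbut-2-en-1-yl)phenyl]-2-methylbut-3-en-1-yl bis[(1S,2R,3S,5S)-2,6,6-trimethylbicyclo[3.1.1]heptan-3-yl]borinate | C=C[C@@H](C)[C@@H](OB([C@H]1C[C@H]2C[C@@H]([C@@H]1C)C2(C)C)[C@H]1C[C@H]2C[C@@H]([C@@H]1C)C2(C)C)c1c(OC)cc(OCOC)c(CC=C(C)C)c1OCOC
F3 | step 3 | 2-bromo-1-methoxy-3,5-bis(methoxymethoxy)-4-(3-methylbut-2-en-1-yl)benzene | COc1cc(OCOC)c(CC=C(C)C)c(OCOC)c1Br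
F4 | step 7 | (2R)-1-[6-methoxy-3-(3-methylbut-2-en-1-yl)-2,4-bis(trimethylsilyloxy)phenyl]-2-methylbutan-1-one | CC[C@@H](C)C(=O)c1c(OC)cc(O[Si](C)(C)C)c(CC=C(C)C)c1O[Si](C)(C)C
F5 | step 10 | (2R)-1-{3-[(dimethylamino)methyl]-4,6-dihydroxy-2-methoxy-5-(3-methylbut-2-en-1-yl)phenyl}-2-methylbutan-1-one | CC[C@@H](C)C(=O)c1c(OC)c(CN(C)C)c(O)c(CC=C(C)C)c1O
F6 | step 10 | (2R)-1-[6-hydroxy-2-methoxy-3-methylidene-5-(3-methylbut-2-en-1-yl)-4-oxocyclohexa-1,5-dien-1-yl]-2-methylbutan-1-one | CC[C@@H](C)C(=O)C1=C(OC)C(=C)C(=O)C(CC=C(C)C)=C1O
A1 | alternative 1 | (2R)-2-methyl-1-(2,4,6-trihydroxyphenyl)butan-1-one | CC[C@@H](C)C(=O)c1c(O)cc(O)cc1O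
A2 | alternative 1 | methyl (8R)-8-methyl-3,5,7-trioxodecanoate | CC[C@@H](C)C(=O)CC(=O)CC(=O)CC(=O)OC
A3 | alternative 1 | (2R)-2-methylbutanoic acid | CC[C@@H](C)C(=O)O
A4 | alternative 2 | 3-{[2,4-diacetoxy-6-methoxy-5-[(2R)-2-methylbutanoyl]-3-(3-methylbut-2-en-1-yl)phenyl]methyl}-6-ethyl-4-hydroxy-5-methyl-2H-pyran-2-one | CCc1oc(=O)c(Cc2c(OC(C)=O)c(CC=C(C)C)c(OC(C)=O)c(C(=O)[C@H](C)CC)c2OC)c(O)c1C
A5 | alternative 2 | 2-{[2,4-diacetoxy-6-methoxy-5-[(2R)-2-methylbutanoyl]-3-(3-methylbut-2-en-1-yl)phenyl]methyl}propanedioyl dichloride | O=C(Cl)C(Cc1c(OC(C)=O)c(CC=C(C)C)c(OC(C)=O)c(C(=O)[C@H](C)CC)c1OC)C(=O)Cl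
A6 | alternative 3 | (2R)-1-[4-(tert-butyldimethylsilyloxy)-2-hydroxy-6-methoxy-3-(3-methylbut-2-enyl)phenyl]-2-methylbutan-1-one | CC[C@@H](C)C(=O)c1c(OC)cc(O[Si](C)(C)C(C)(C)C)c(CC=C(C)C)c1O
A7 | alternative 3 | 3-(tert-butyldimethylsilyloxy)-5-methoxy-2-(3-methylbut-2-enyl)phenyl (2R)-2-methylbutanoate | CC[C@@H](C)C(=O)Oc1cc(OC)cc(O[Si](C)(C)C(C)(C)C)c1CC=C(C)C
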